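The cyclohexenone ring is closed by one enantioselective Diels–Alder reaction; ring atoms are numbered from the ketone carbon C1 through the hydroxymethyl-bearing C2 to the butenoate-bearing C6. A 1-silyloxy-4-isopropyl diene supplies C2–C5 and an (E)-3-acyloxyacrolein that already carries the protected butenoate supplies C6 and C1, so the C1–C2 and C5–C6 bonds form together. The step exploits the trans C5/C6 and cis C4/C5 pattern of the ring: E,E-diene and E-dienophile set C5 and C6, and the diene oxygen, delivered to C2 cis to isopropyl, is later moved suprafacially to C4 as the isobutyrate by a [3,3] shift after the C1 formyl group has been degraded to the ketone.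

Key step: step 5

Remark: in the Why lines C1–C6 always mean the ring atoms defined above, whatever the locants in the systematic names; compounds 1 and 4 are taken as catalogue compounds.
Assumption: the oxazaborolidinium catalyst follows its usual formyl C–H···O transition-state model, so that the (S)-catalyst gives 11; if the sense of induction is the opposite, the (R)-catalyst is used and nothing else changes.

Step 1
Reactants: 1 2-[(tert-butyldiphenylsilyl)oxy]acetaldehyde; 2 2-methylpropanedioic acid (methylmalonic acid)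
Product: 3 (2E)-4-[(tert-butyldiphenylsilyl)oxy]-2-methylbut-2-enoic acid
Conditions: pyridine, piperidine (0.1 equiv), 90 °C
Reagents that add atoms: none
Why: Knoevenagel condensation with decarboxylation (Doebner modification) should give the conjugated acid directly; the decarboxylative elimination under thermodynamic control favours the E alkene, and no stereocentre is formed.

Step 2
Reactants: 3 (2E)-4-[(tert-butyldiphenylsilyl)oxy]-2-methylbut-2-enoic acid; 4 tetrabutylammonium (1E)-3-oxoprop-1-en-1-olate (malonaldehyde tetrabutylammonium salt)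
Product: 6 (1E)-3-oxoprop-1-en-1-yl (2E)-4-[(tert-butyldiphenylsilyl)oxy]-2-methylbut-2-enoate, via acid chloride 5 (not isolated)
Conditions: 1-chloro-N,N,2-trimethylprop-1-en-1-amine, CH2Cl2, 0 °C; then 4, CH2Cl2, −20 °C to rt
Reagents that add atoms: 1-chloro-N,N,2-trimethylprop-1-en-1-amine, CC(C)=C(Cl)N(C)C (supplies only the chlorine of 5)
Why: Neutral acid chloride formation (Ghosez reagent) spares the silyl ether, and O-acylation of the ambident malonaldehyde enolate by the hard acyl chloride should give the (E)-3-acyloxyacrolein, a vinylogous mixed anhydride; no stereocentre is formed.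

Step 3
Reactants: 7 3-methylbutanal; 8 (triphenylphosphoranylidene)acetaldehyde
Product: 9 (2E)-5-methylhex-2-enal
Conditions: toluene, 80 °C (7 in excess)
Reagents that add atoms: none
Why: Wittig two-carbon homologation with the stabilised formyl ylide is E-selective; excess 7 suppresses a second homologation.

Step 4
Reactants: 9 (2E)-5-methylhex-2-enal
Product: 10 triethyl{[(1E,3E)-5-methylhexa-1,3-dien-1-yl]oxy}silane
Conditions: Et3SiOTf, Et3N, Et2O, 0 °C to rt
Reagents that add atoms: triethylsilyl trifluoromethanesulfonate, CC[Si](CC)(CC)OS(=O)(=O)C(F)(F)F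
Why: Soft enolisation (O-silylation of the enal, then γ-deprotonation by the amine) should give the 1-silyloxy-1,3-diene with the (1E,3E) isomer predominant; the minor 1Z isomer cannot reach the s-cis conformation, stays inert in step 5 and is removed there.

Step 5
Reactants: 10 triethyl{[(1E,3E)-5-methylhexa-1,3-dien-1-yl]oxy}silane; 6 (1E)-3-oxoprop-1-en-1-yl (2E)-4-[(tert-butyldiphenylsilyl)oxy]-2-methylbut-2-enoate
Product: 11 (1R,2S,5R,6S)-6-formyl-2-(propan-2-yl)-5-[(triethylsilyl)oxy]cyclohex-3-en-1-yl (2E)-4-[(tert-butyldiphenylsilyl)oxy]-2-methylbut-2-enoate (formyl, silyloxy and isopropyl groups all cis; butenoate trans to them)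
Conditions: (S)-1-(2-methylphenyl)-3,3-diphenyltetrahydro-1H,3H-pyrrolo[1,2-c][1,3,2]oxazaborole·HN(SO2CF3)2 (20 mol%), CH2Cl2, −78 to −40 °C
Reagents that add atoms: none
Why: The cationic oxazaborolidinium binds the formyl oxygen of 6 and lowers its LUMO, and the diene adds in a concerted but asynchronous normal-demand [4+2] cycloaddition in which the C5–C6 bond is more advanced than the C1–C2 bond. The closest known reaction type is the oxazaborolidinium-catalysed Diels–Alder reaction of α,β-unsaturated aldehydes with 1-oxygenated dienes. The six-membered carbocycle closes intermolecularly in the suprafacial [4π+2π] mode through the endo transition state (formyl group under the diene). C2 and C5 come out cis because both diene alkenes are E, C6 is trans to C1 because the dienophile is E, the endo rule places the formyl group cis to the C2 silyloxy group and therefore the C6 ester trans to the C5 isopropyl group, and the absolute configuration is set by the catalyst, which shields one face of the bound enal. The step needs ortho regioselectivity, which the silyloxy donor secures by placing the largest HOMO coefficient on the isopropyl-bearing diene terminus that pairs with the β-carbon of the enal.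

Step 6
Reactants: 11 (1R,2S,5R,6S)-6-formyl-2-(propan-2-yl)-5-[(triethylsilyl)oxy]cyclohex-3-en-1-yl (2E)-4-[(tert-butyldiphenylsilyl)oxy]-2-methylbut-2-enoate
Product: 12 (1S,2R,5S,6R)-6-{[(2E)-4-[(tert-butyldiphenylsilyl)oxy]-2-methylbut-2-enoyl]oxy}-5-(propan-2-yl)-2-[(triethylsilyl)oxy]cyclohex-3-ene-1-carboxylic acid
Conditions: NaClO2, NaH2PO4, 2-methylbut-2-ene, t-BuOH/H2O, 0 °C
Reagents that add atoms: sodium chlorite, [Na+].[O-]Cl=O
Why: Pinnick oxidation is buffered and the hypochlorite by-product is scavenged, so the alkenes, esters and silyl ethers should survive; the weakly acidic medium avoids β-elimination, and C1 is not epimerised (its configuration is lost in step 7 anyway).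

Step 7
Reactants: 12 (1S,2R,5S,6R)-6-{[(2E)-4-[(tert-butyldiphenylsilyl)oxy]-2-methylbut-2-enoyl]oxy}-5-(propan-2-yl)-2-[(triethylsilyl)oxy]cyclohex-3-ene-1-carboxylic acid
Product: 14 (1R,2S,5R)-6-oxo-2-(propan-2-yl)-5-[(triethylsilyl)oxy]cyclohex-3-en-1-yl (2E)-4-[(tert-butyldiphenylsilyl)oxy]-2-methylbut-2-enoate, via hydroperoxide 13 (not isolated)
Conditions: 9-mesityl-10-methylacridinium tetrafluoroborate (5 mol%), 2,6-lutidine (0.2 equiv), O2 (1 atm), ClCH2CH2Cl, blue LEDs, rt; then Ac2O, pyridine, 0 °C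
Reagents that add atoms: dioxygen, O=O
Why: Photoredox decarboxylative oxygenation: the excited acridinium oxidises the carboxylate, loss of CO2 gives the secondary C1 radical, O2 traps it faster than a 1,2-acyloxy shift can occur, and the hydroperoxide 13 is dehydrated to the ketone by acetylation and loss of acetate (Kornblum–DeLaMare type); C2, C5 and C6 are untouched.

Step 8
Reactants: 14 (1R,2S,5R)-6-oxo-2-(propan-2-yl)-5-[(triethylsilyl)oxy]cyclohex-3-en-1-yl (2E)-4-[(tert-butyldiphenylsilyl)oxy]-2-methylbut-2-enoate; 15 2-methylpropanoic anhydride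
Product: 16 (1R,2S,5R)-5-[(2-methylpropanoyl)oxy]-6-oxo-2-(propan-2-yl)cyclohex-3-en-1-yl (2E)-4-[(tert-butyldiphenylsilyl)oxy]-2-methylbut-2-enoate
Conditions: Bi(OTf)3 (5 mol%), MeCN, −20 to 0 °C
Reagents that add atoms: none
Why: Lewis-acid-catalysed direct conversion of a silyl ether into an ester: the labile secondary triethylsilyl ether is acylated on oxygen and loses silicon, while the primary tert-butyldiphenylsilyl ether should stay; the C2–O bond is not broken, so C2 keeps its configuration.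

Step 9
Reactants: 16 (1R,2S,5R)-5-[(2-methylpropanoyl)oxy]-6-oxo-2-(propan-2-yl)cyclohex-3-en-1-yl (2E)-4-[(tert-butyldiphenylsilyl)oxy]-2-methylbut-2-enoate
Product: 17 (1R,5S,6S)-5-[(2-methylpropanoyl)oxy]-2-oxo-6-(propan-2-yl)cyclohex-3-en-1-yl (2E)-4-[(tert-butyldiphenylsilyl)oxy]-2-methylbut-2-enoate
Conditions: PdCl2(MeCN)2 (10 mol%), THF, rt
Reagents that add atoms: none
Why: [3,3]-Sigmatropic shift of an allylic ester catalysed by divalent palladium (Overman-type cyclisation-induced rearrangement): the ester carbonyl oxygen attacks C4 of the palladium-bound C3=C4 alkene on the face it already occupies and the 1,3-dioxan-2-ylium intermediate opens at C2–O, so the new C4 stereocentre is set by suprafacial chirality transfer from C2 (cis to the C5 isopropyl group); conjugation of the new C2=C3 alkene with the C1 ketone drives the equilibrium.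

Step 10
Reactants: 17 (1R,5S,6S)-5-[(2-methylpropanoyl)oxy]-2-oxo-6-(propan-2-yl)cyclohex-3-en-1-yl (2E)-4-[(tert-butyldiphenylsilyl)oxy]-2-methylbut-2-enoate; 18 formaldehyde
Product: 19 (1R,5S,6S)-3-(hydroxymethyl)-5-[(2-methylpropanoyl)oxy]-2-oxo-6-(propan-2-yl)cyclohex-3-en-1-yl (2E)-4-[(tert-butyldiphenylsilyl)oxy]-2-methylbut-2-enoate
Conditions: 18 (37% aqueous), 4-(dimethylamino)pyridine (0.3 equiv), THF/H2O, rt
Reagents that add atoms: none
Why: Morita–Baylis–Hillman reaction: the amine adds to C3, the C2 enolate adds to formaldehyde and elimination restores the enone; the trisubstituted butenoate is not an acceptor under these conditions, and no stereocentre is formed.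

Step 11
Reactants: 19 (1R,5S,6S)-3-(hydroxymethyl)-5-[(2-methylpropanoyl)oxy]-2-oxo-6-(propan-2-yl)cyclohex-3-en-1-yl (2E)-4-[(tert-butyldiphenylsilyl)oxy]-2-methylbut-2-enoate
Product: 20 (1R,5S,6S)-3-(hydroxymethyl)-5-[(2-methylpropanoyl)oxy]-2-oxo-6-(propan-2-yl)cyclohex-3-en-1-yl (2E)-4-hydroxy-2-methylbut-2-enoate (CNP0254776.1)
Conditions: HF·pyridine, pyridine, THF, 0 °C to rt
Reagents that add atoms: none
Why: Fluoride cleavage of the silyl ether under buffered, weakly acidic conditions should leave both esters and the enone untouched and avoids base-induced acyl migration at the α-acyloxy ketone.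

Compound list
1 | 2-[(tert-butyldiphenylsilyl)oxy]acetaldehyde | O=CCO[Si](c1ccccc1)(c1ccccc1)C(C)(C)C | starting material
2 | 2-methylpropanedioic acid (methylmalonic acid) | CC(C(=O)O)C(=O)O | starting material
3 | (2E)-4-[(tert-butyldiphenylsilyl)oxy]-2-methylbut-2-enoic acid | C/C(=C\CO[Si](c1ccccc1)(c1ccccc1)C(C)(C)C)C(=O)O | intermediate
4 | tetrabutylammonium (1E)-3-oxoprop-1-en-1-olate | CCCC[N+](CCCC)(CCCC)CCCC.[O-]/C=C/C=O | starting material
5 | (2E)-4-[(tert-butyldiphenylsilyl)oxy]-2-methylbut-2-enoyl chloride | C/C(=C\CO[Si](c1ccccc1)(c1ccccc1)C(C)(C)C)C(=O)Cl | intermediate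
6 | (1E)-3-oxoprop-1-en-1-yl (2E)-4-[(tert-butyldiphenylsilyl)oxy]-2-methylbut-2-enoate | C/C(=C\CO[Si](c1ccccc1)(c1ccccc1)C(C)(C)C)C(=O)O/C=C/C=O | intermediate
7 | 3-methylbutanal | CC(C)CC=O | starting material
8 | (triphenylphosphoranylidene)acetaldehyde | O=CC=P(c1ccccc1)(c1ccccc1)c1ccccc1 | starting material
9 | (2E)-5-methylhex-2-enal | CC(C)C/C=C/C=O | intermediate
10 | triethyl{[(1E,3E)-5-methylhexa-1,3-dien-1-yl]oxy}silane | CC[Si](CC)(CC)O/C=C/C=C/C(C)C | intermediate
11 | (1R,2S,5R,6S)-6-formyl-2-(propan-2-yl)-5-[(triethylsilyl)oxy]cyclohex-3-en-1-yl (2E)-4-[(tert-butyldiphenylsilyl)oxy]-2-methylbut-2-enoate | C/C(=C\CO[Si](c1ccccc1)(c1ccccc1)C(C)(C)C)C(=O)O[C@H]1[C@H](C=O)[C@H](O[Si](CC)(CC)CC)C=C[C@@H]1C(C)C | intermediate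
12 | (1S,2R,5S,6R)-6-{[(2E)-4-[(tert-butyldiphenylsilyl)oxy]-2-methylbut-2-enoyl]oxy}-5-(propan-2-yl)-2-[(triethylsilyl)oxy]cyclohex-3-ene-1-carboxylic acid | C/C(=C\CO[Si](c1ccccc1)(c1ccccc1)C(C)(C)C)C(=O)O[C@H]1[C@H](C(=O)O)[C@H](O[Si](CC)(CC)CC)C=C[C@@H]1C(C)C | intermediate
13 | (1R,2S,5R)-6-hydroperoxy-2-(propan-2-yl)-5-[(triethylsilyl)oxy]cyclohex-3-en-1-yl (2E)-4-[(tert-butyldiphenylsilyl)oxy]-2-methylbut-2-enoate (both epimers at the hydroperoxy carbon) | C/C(=C\CO[Si](c1ccccc1)(c1ccccc1)C(C)(C)C)C(=O)O[C@H]1C(OO)[C@H](O[Si](CC)(CC)CC)C=C[C@@H]1C(C)C | intermediate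
14 | (1R,2S,5R)-6-oxo-2-(propan-2-yl)-5-[(triethylsilyl)oxy]cyclohex-3-en-1-yl (2E)-4-[(tert-butyldiphenylsilyl)oxy]-2-methylbut-2-enoate | C/C(=C\CO[Si](c1ccccc1)(c1ccccc1)C(C)(C)C)C(=O)O[C@H]1C(=O)[C@H](O[Si](CC)(CC)CC)C=C[C@@H]1C(C)C | intermediate
15 | 2-methylpropanoic anhydride | CC(C)C(=O)OC(=O)C(C)C | starting material
16 | (1R,2S,5R)-5-[(2-methylpropanoyl)oxy]-6-oxo-2-(propan-2-yl)cyclohex-3-en-1-yl (2E)-4-[(tert-butyldiphenylsilyl)oxy]-2-methylbut-2-enoate | C/C(=C\CO[Si](c1ccccc1)(c1ccccc1)C(C)(C)C)C(=O)O[C@H]1C(=O)[C@H](OC(=O)C(C)C)C=C[C@@H]1C(C)C | intermediate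
17 | (1R,5S,6S)-5-[(2-methylpropanoyl)oxy]-2-oxo-6-(propan-2-yl)cyclohex-3-en-1-yl (2E)-4-[(tert-butyldiphenylsilyl)oxy]-2-methylbut-2-enoate | C/C(=C\CO[Si](c1ccccc1)(c1ccccc1)C(C)(C)C)C(=O)O[C@H]1C(=O)C=C[C@H](OC(=O)C(C)C)[C@@H]1C(C)C | intermediate
18 | formaldehyde | C=O | starting material
19 | (1R,5S,6S)-3-(hydroxymethyl)-5-[(2-methylpropanoyl)oxy]-2-oxo-6-(propan-2-yl)cyclohex-3-en-1-yl (2E)-4-[(tert-butyldiphenylsilyl)oxy]-2-methylbut-2-enoate | C/C(=C\CO[Si](c1ccccc1)(c1ccccc1)C(C)(C)C)C(=O)O[C@H]1C(=O)C(CO)=C[C@H](OC(=O)C(C)C)[C@@H]1C(C)C | intermediate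
20 | (1R,5S,6S)-3-(hydroxymethyl)-5-[(2-methylpropanoyl)oxy]-2-oxo-6-(propan-2-yl)cyclohex-3-en-1-yl (2E)-4-hydroxy-2-methylbut-2-enoate | C/C(=C\CO)C(=O)O[C@H]1C(=O)C(CO)=C[C@H](OC(=O)C(C)C)[C@@H]1C(C)C | target

Total step count: 11. Longest linear sequence: 9 steps (steps 1, 2 and 5–11; the branch through steps 3, 4 and 5–11 is equally long).

Steps most likely to fail

Step 5. The catalyst may discriminate the enal faces poorly, or the union may run stepwise (Mukaiyama–Michael addition of the silyl dienol ether) and stop at an open-chain adduct or erode the endo preference. The fallback replaces catalyst control by auxiliary control; it sets out from acid 3 and diene 10 and comes back at acid 12, so that aldehyde 11 and step 6 are bypassed. Acid 3 is added (N-methylmorpholine cat., CH2Cl2) across the triple bond of (4R)-4-benzyl-3-(prop-2-ynoyl)-1,3-oxazolidin-2-one F1, itself made from propiolic acid, pivaloyl chloride and the lithium salt of the oxazolidinone, to give the (E)-acyloxyacryloyl imide (4R)-4-benzyl-3-[(2E)-3-{[(2E)-4-[(tert-butyldiphenylsilyl)oxy]-2-methylbut-2-enoyl]oxy}prop-2-enoyl]-1,3-oxazolidin-2-one F2. Et2AlCl (1.4 equiv, CH2Cl2, −78 °C) chelates the two imide carbonyls, the benzyl group covers one face of the s-cis enoyl unit, and cycloaddition with 10 should give, with the same ortho and endo preferences, the imide cycloadduct (1R,2S,5R,6S)-6-{[(4R)-4-benzyl-2-oxo-1,3-oxazolidin-3-yl]carbonyl}-2-(propan-2-yl)-5-[(triethylsilyl)oxy]cyclohex-3-en-1-yl (2E)-4-[(tert-butyldiphenylsilyl)oxy]-2-methylbut-2-enoate F3. LiOH and H2O2 (THF/H2O, 0 °C) then remove the auxiliary and give 12.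

Step 7. The hindered carboxylate may be oxidised inefficiently by the excited photocatalyst, the C1 radical may undergo 1,2-acyloxy migration before oxygen trapping, or the C3=C4 double bond may migrate during the dehydration of the hydroperoxide. The fallback is a Barton radical-chain decarboxylation; it sets out from 12 and comes back at 14. Acid 12 is coupled with N-hydroxypyridine-2-thione (DCC, CH2Cl2, dark) to the thiohydroxamate ester 2-thioxopyridin-1(2H)-yl (1S,2R,5S,6R)-6-{[(2E)-4-[(tert-butyldiphenylsilyl)oxy]-2-methylbut-2-enoyl]oxy}-5-(propan-2-yl)-2-[(triethylsilyl)oxy]cyclohex-3-ene-1-carboxylate F4. Visible light, O2 and t-BuSH (toluene, 0 °C), then P(OMe)3, should give the secondary alcohol (1R,2S,5R)-6-hydroxy-2-(propan-2-yl)-5-[(triethylsilyl)oxy]cyclohex-3-en-1-yl (2E)-4-[(tert-butyldiphenylsilyl)oxy]-2-methylbut-2-enoate F5 as a mixture of epimers at the carbinol carbon, and Dess–Martin periodinane (NaHCO3, CH2Cl2) oxidises it to 14.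

Step 10. Addition of the nucleophilic catalyst to the hindered C3 may be slow, and acyl transfer from the α-acyloxy ketone to the catalyst or to water may compete. The fallback is a cross-coupling route; it sets out from 17 and comes back at 19. Iodine and pyridine (CH2Cl2, rt; conjugate addition of pyridine, iodination of the enolate, elimination) should give the 2-iodoenone (1R,5R,6S)-3-iodo-5-[(2-methylpropanoyl)oxy]-2-oxo-6-(propan-2-yl)cyclohex-3-en-1-yl (2E)-4-[(tert-butyldiphenylsilyl)oxy]-2-methylbut-2-enoate F6, and Stille coupling with (tributylstannyl)methanol (Pd(PPh3)4, a zerovalent palladium complex, dioxane, 80 °C) gives 19.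

Further compounds
F1 | step 5 | (4R)-4-benzyl-3-(prop-2-ynoyl)-1,3-oxazolidin-2-one | C#CC(=O)N1[C@H](Cc2ccccc2)COC1=O
F2 | step 5 | (4R)-4-benzyl-3-[(2E)-3-{[(2E)-4-[(tert-butyldiphenylsilyl)oxy]-2-methylbut-2-enoyl]oxy}prop-2-enoyl]-1,3-oxazolidin-2-one | C/C(=C\CO[Si](c1ccccc1)(c1ccccc1)C(C)(C)C)C(=O)O/C=C/C(=O)N1[C@H](Cc2ccccc2)COC1=O
F3 | step 5 | (1R,2S,5R,6S)-6-{[(4R)-4-benzyl-2-oxo-1,3-oxazolidin-3-yl]carbonyl}-2-(propan-2-yl)-5-[(triethylsilyl)oxy]cyclohex-3-en-1-yl (2E)-4-[(tert-butyldiphenylsilyl)oxy]-2-methylbut-2-enoate | C/C(=C\CO[Si](c1ccccc1)(c1ccccc1)C(C)(C)C)C(=O)O[C@H]1[C@H](C(=O)N2[C@H](Cc3ccccc3)COC2=O)[C@H](O[Si](CC)(CC)CC)C=C[C@@H]1C(C)C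
F4 | step 7 | 2-thioxopyridin-1(2H)-yl (1S,2R,5S,6R)-6-{[(2E)-4-[(tert-butyldiphenylsilyl)oxy]-2-methylbut-2-enoyl]oxy}-5-(propan-2-yl)-2-[(triethylsilyl)oxy]cyclohex-3-ene-1-carboxylate | C/C(=C\CO[Si](c1ccccc1)(c1ccccc1)C(C)(C)C)C(=O)O[C@H]1[C@H](C(=O)On2ccccc2=S)[C@H](O[Si](CC)(CC)CC)C=C[C@@H]1C(C)C
F5 | step 7 | (1R,2S,5R)-6-hydroxy-2-(propan-2-yl)-5-[(triethylsilyl)oxy]cyclohex-3-en-1-yl (2E)-4-[(tert-butyldiphenylsilyl)oxy]-2-methylbut-2-enoate (both epimers at the carbinol carbon) | C/C(=C\CO[Si](c1ccccc1)(c1ccccc1)C(C)(C)C)C(=O)O[C@H]1C(O)[C@H](O[Si](CC)(CC)CC)C=C[C@@H]1C(C)C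
F6 | step 10 | (1R,5R,6S)-3-iodo-5-[(2-methylpropanoyl)oxy]-2-oxo-6-(propan-2-yl)cyclohex-3-en-1-yl (2E)-4-[(tert-butyldiphenylsilyl)oxy]-2-methylbut-2-enoate | C/C(=C\CO[Si](c1ccccc1)(c1ccccc1)C(C)(C)C)C(=O)O[C@H]1C(=O)C(I)=C[C@H](OC(=O)C(C)C)[C@@H]1C(C)C
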